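Read at 1.5 min, the flasks zeta, theta and delta share one charge and differ in temperature.

common to all: starting material 0.44 M; reagent 0.484 M; free catalyst 4.0 mM; second catalyst 0.53 mM; time 1.5 min

| flask | temperature |
|---|---|
| zeta | −20 °C |
| theta | −35 °C |
| delta | −5 °C |

    starting material + free catalyst → free catalyst + open intermediate (k1 = 4.1 M⁻¹ s⁻¹, Ea1 = 41.0 kJ mol⁻¹)
    second catalyst + open intermediate ⇌ catalyst intermediate (K2 = 12 M⁻¹, k2 = 320 M⁻¹ s⁻¹, Ea2 = 37.0 kJ mol⁻¹, ΔH2 = 7.00 kJ mol⁻¹)
    reagent + catalyst intermediate ⇌ second catalyst + product (K3 = 0.083, k3 = 6.4 M⁻¹ s⁻¹, Ea3 = 46.0 kJ mol⁻¹, ΔH3 = 20.0 kJ mol⁻¹)
    (constants at −20 °C)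

- the constants hold at −20 °C; other temperatures follow from the activation energies and enthalpies

- the flask that comes out highest in amount of product, in percent of the starting material charged, or "all alike" when all lie within 1.5 percentage points (zeta / theta / delta / all alike)
- product at the end, in percent of the starting material charged, zeta
- product at the end, in percent of the starting material charged, theta
- product at the end, in percent of the starting material charged, delta

My own reckoning starts from zeta. Free catalyst comes out of the first step unchanged, so starting material falls pseudo-first-order, and the amount a opened by the time of reading is

a = 0.44 M × (1 − exp(−4.1 M⁻¹ s⁻¹ × 4.0 mM × 1.5 min)) = 0.339 M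

Adding the second and third equations cancels second catalyst and catalyst intermediate. What remains is open intermediate + reagent ⇌ product, with overall constant

K = 12 M⁻¹ × 0.083 = 0.996 M⁻¹

The second catalyst charge of 0.53 mM is too small to count against 0.44 M. The balance for the product x, with c the reagent charge 0.484 M, is therefore

x = K(a − x)(c − x)

Its smaller root, in percent of the starting material charged, is 21.5 %. This is the opened ceiling: the product at which the material opened so far stands in equilibrium with reagent. Product starts below this line, and the reckoning does not say how far below it zeta stands at the time of reading.

The neighbouring flask is zeta with 0.0010 M of free catalyst, a quarter of the charge. Its opening runs more slowly: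

a = 0.136 M, ceiling 9.44 %

The two flasks have the same K and the same reagent, so they part through the opened amount, and the neighbour's ceiling is 0.439 of zeta's.

The forecast names delta as highest, with 12.9 % for zeta, 2.3 % for theta and 34.6 % for delta, on the ground that warming “speeds every step and also shifts both endothermic equilibria toward product”.

The simulation gives delta as highest, with 13.0 % for zeta, 2.38 % for theta and 34.6 % for delta, so the forecast holds within the tolerance.

Zeta stands at 60.5 % of its opened ceiling, yet the back reaction is already running there. With the undoing of second catalyst + product into reagent + catalyst intermediate struck out, zeta gives 18.7 %, which is 5.7 percentage points more. In delta, part of what holds product at 34.6 % is that undoing acting together with the undoing of catalyst intermediate into second catalyst + open intermediate: delta gives 57.2 % with the former struck out and 63.1 % with the latter.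

Left until 6.0 min, zeta has a = 0.439 M, and its ceiling becomes 26.7 %. That flask reads 26.0 %.

Its constants were chosen freely.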